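**Plan**

1. Retrosynthetic cuts: first the C8–CH(Ph) bond (late Michael addition, aldehyde then oxidised to the acid); then, in one operation, the ring-fusion bond C4a–C8a and the C2–C3 bond of the pyran ring (O1–C2 forms in the same flask); then C6–prenyl at the quaternary carbon and C6–CH2(cyclobutyl).
2. Enabling feature: ring B (O1, C2, C3, C4, C4a, C8a) is the C4 ketone whose two α-carbons (C4a and C3) are bonded to carboxyl-level carbons (C8a and C2) that share O1. The ketone side chain is therefore acylated twice: at C4a by an acylketene carbon, which closes ring A (C4a, C5, C6, C7, C8, C8a), and at C3 by an O-acetyl carbon. Helpers: the C5 oxygen is a methyl enol ether (only the C8a oxygen can become O1), ring B is made at the γ-pyrone level, and a tert-butyl ester serves as latent ketene.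
3. Forward order: cyclobutylmethyl iodide from verbenone; acetoacetate alkylation; enamine-controlled prenylation; ketone to alkyne; ester to β-keto ester; ynone; (Z)-methoxy-enone; key step (ring A, then ring B); 1,4-reduction; O-demethylation; Michael addition at C8; oxidation.
4. Stereochemistry: cyclobutane centres from (1S)-(−)-verbenone; C6 from the (R)-valine tert-butyl ester enamine; C2 from ligand-controlled copper hydride addition and C3 (cis) from kinetic protonation; the benzylic centre from the (S)-diarylprolinol silyl ether catalyst.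
5. Numbering and names: chromene numbering of the bicyclic core throughout; CbCH2 = [(1R,3S)-2,2-dimethyl-3-(prop-1-en-2-yl)cyclobutyl]methyl (1,3-cis); prenyl = 3-methylbut-2-en-1-yl.

Key step: step 12

Remark: the target is an enolised β-triketone, so its tautomers are treated as one compound and every enolisable intermediate is drawn as a single tautomer.

**Route**

Step 1
Reactants: 1 (1S,5S)-(−)-verbenone
Product: 2 (1S,3R)-3-acetyl-2,2-dimethylcyclobutane-1-carboxylic acid (cis-pinononic acid)
Conditions: RuCl3·xH2O (2 mol %), NaIO4 (4.2 equiv), CCl4/MeCN/H2O, rt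
Reagents that add atoms: sodium periodate, [Na+].[O-]I(=O)(=O)=O; water, O
Why: Oxidative cleavage of the enone C=C by RuO4 formed in the flask, with loss of CO2 from the α-keto acid, is the standard passage from verbenone to cis-pinononic acid, and both ring stereocentres are carried over untouched from the terpene.

Step 2
Reactants: 2 (1S,3R)-3-acetyl-2,2-dimethylcyclobutane-1-carboxylic acid
Product: 3 (1S,3S)-2,2-dimethyl-3-(prop-1-en-2-yl)cyclobutane-1-carboxylic acid
Conditions: Ph3PCH3Br (2.5 equiv), KOtBu (2.5 equiv), THF, 0 °C to rt; then dilute HCl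
Reagents that add atoms: methyltriphenylphosphonium bromide, C[P+](c1ccccc1)(c1ccccc1)c1ccccc1.[Br-]
Why: Wittig methylenation of the methyl ketone on the carboxylate salt should give the isopropenyl group, and any base-induced equilibration at the ketone α-carbon can only favour the wanted, more stable 1,3-cis arrangement.

Step 3
Reactants: 3 (1S,3S)-2,2-dimethyl-3-(prop-1-en-2-yl)cyclobutane-1-carboxylic acid
Product: 4 [(1S,3S)-2,2-dimethyl-3-(prop-1-en-2-yl)cyclobutyl]methanol
Conditions: LiAlH4, THF, 0 °C to rt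
Reagents that add atoms: none
Why: Hydride reduction of the acid to the primary alcohol leaves the isolated alkene and both stereocentres untouched.

Step 4
Reactants: 4 [(1S,3S)-2,2-dimethyl-3-(prop-1-en-2-yl)cyclobutyl]methanol
Product: 5 (1S,3S)-1-(iodomethyl)-2,2-dimethyl-3-(prop-1-en-2-yl)cyclobutane
Conditions: I2, PPh3, imidazole, CH2Cl2, 0 °C
Reagents that add atoms: iodine, II
Why: Appel-type iodination replaces the primary hydroxyl by SN2 at the CH2 group, so no stereocentre is involved.

Step 5
Reactants: 5 (1S,3S)-1-(iodomethyl)-2,2-dimethyl-3-(prop-1-en-2-yl)cyclobutane; 6 methyl acetoacetate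
Product: 7 methyl 2-(CbCH2)-3-oxobutanoate (both C2 epimers)
Conditions: NaH, THF/DMF, 0 to 60 °C
Reagents that add atoms: none
Why: C-alkylation of the acetoacetate enolate by the primary iodide is a standard acetoacetic ester alkylation, and the new α-centre is formed unselectively because it becomes planar in the next step.

Step 6
Reactants: 7 methyl 2-(CbCH2)-3-oxobutanoate; 8 tert-butyl (R)-valinate
Product: 9 methyl (2Z)-3-{[(2R)-1-tert-butoxy-3-methyl-1-oxobutan-2-yl]amino}-2-(CbCH2)but-2-enoate
Conditions: 4 Å molecular sieves, AcOH (5 mol %), toluene, 50 °C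
Reagents that add atoms: none
Why: Condensation of the primary amine with the ketone of the β-keto ester gives the hydrogen-bonded (Z)-enamino ester, which erases the α-centre of 7 and installs the stereocontrolling auxiliary.

Step 7
Reactants: 9 methyl (2Z)-3-{[(2R)-1-tert-butoxy-3-methyl-1-oxobutan-2-yl]amino}-2-(CbCH2)but-2-enoate
Product: 11 methyl (2S)-2-acetyl-2-(CbCH2)-5-methylhex-4-enoate, via ketimine 10 (not isolated)
Conditions: LiN(i-Pr)2, toluene, HMPA (1 equiv), −78 °C; prenyl bromide, −78 to −20 °C; then 10% aqueous citric acid, rt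
Reagents that add atoms: prenyl bromide, CC(C)=CCBr; water, O
Why: Alkylation of the chelated lithium aza-enolate of a valine tert-butyl ester enamine is an established route to acyclic α,α-dialkyl β-keto esters; under these conditions the (R)-auxiliary should direct prenyl bromide to one face of the chelate and set the quaternary carbon (later C6) as S, after which mild acid hydrolyses ketimine 10 and returns the auxiliary.

Step 8
Reactants: 11 methyl (2S)-2-acetyl-2-(CbCH2)-5-methylhex-4-enoate
Product: 13 methyl (2S)-2-(CbCH2)-2-ethynyl-5-methylhex-4-enoate, via enol phosphate 12 (not isolated)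
Conditions: LiN(i-Pr)2 (1.1 equiv), THF, −78 °C; ClP(O)(OEt)2; LiN(i-Pr)2 (2.3 equiv), −78 to 0 °C; then H2O
Reagents that add atoms: none
Why: Kinetic enolisation of the methyl ketone (its only enolisable side), O-phosphorylation and base-induced elimination of phosphate is a known one-flask conversion of methyl ketones into terminal alkynes, and the quaternary centre has no α-hydrogen and cannot epimerise.

Step 9
Reactants: 13 methyl (2S)-2-(CbCH2)-2-ethynyl-5-methylhex-4-enoate
Product: 14 tert-butyl (4S)-4-(CbCH2)-4-ethynyl-7-methyl-3-oxooct-6-enoate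
Conditions: tert-butyl acetate, LiN(i-Pr)2 (3.5 equiv each), THF, −78 °C; add 13, −78 to −20 °C; then aqueous NH4Cl
Reagents that add atoms: tert-butyl acetate, CC(=O)OC(C)(C)C
Why: Crossed Claisen condensation of the ester enolate with the non-enolisable methyl ester is driven by deprotonation of the β-keto ester formed, the excess enolate covering the acidic alkyne hydrogen.

Step 10
Reactants: 14 tert-butyl (4S)-4-(CbCH2)-4-ethynyl-7-methyl-3-oxooct-6-enoate
Product: 15 tert-butyl (4S)-4-(CbCH2)-4-prenyl-3,7-dioxonon-5-ynoate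
Conditions: LiN(i-Pr)2 (2.2 equiv), THF, −78 °C; EtC(=O)N(OMe)Me, −78 to 0 °C; then aqueous NH4Cl
Reagents that add atoms: N-methoxy-N-methylpropanamide, CCC(=O)N(C)OC
Why: In the dianion the lithium acetylide is far more nucleophilic than the β-keto ester enolate, and its acylation by an N-methoxy-N-methylamide stops at the chelated tetrahedral adduct, so the ynone should form without over-addition.

Step 11
Reactants: 15 tert-butyl (4S)-4-(CbCH2)-4-prenyl-3,7-dioxonon-5-ynoate
Product: 16 tert-butyl (4S,5Z)-4-(CbCH2)-5-methoxy-4-prenyl-3,7-dioxonon-5-enoate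
Conditions: NaOMe (1.2 equiv), MeOH, 0 °C to rt; then AcOH
Reagents that add atoms: methanol, CO
Why: Oxa-Michael addition of methoxide to the β-carbon of the ynone with anti protonation should give the (Z)-β-methoxy enone, which places the bulky quaternary carbon trans to the acyl group and puts the methyl mask regiospecifically on the future C5 oxygen.

Step 12
Reactants: 16 tert-butyl (4S,5Z)-4-(CbCH2)-5-methoxy-4-prenyl-3,7-dioxonon-5-enoate
Product: 21 (6S)-6-(CbCH2)-5-methoxy-2,3-dimethyl-6-prenyl-4H-chromene-4,7(6H)-dione, via acylketene 17 (not isolated), via hydroxy dienone 18 (not isolated), via enol acetate 19 (not isolated), via triketone 20 (not isolated)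
Conditions: Ac2O (6 equiv), NaOAc (3 equiv), xylene, 140 °C, sealed tube
Reagents that add atoms: acetic anhydride, CC(=O)OC(C)=O
Why: Proposed new method: heating expels tert-butanol from the β-keto ester to give acylketene 17, whose ketene carbon is attacked by the α-carbon of the (Z)-β-methoxy enone (6-(enolendo)-exo-dig C-acylation, the enol ether being restored by proton loss), so ring A closes through the C4a–C8a bond to give 18; the closest known reactions are the capture of thermally generated acylketenes by enol ethers and enaminones and the Claisen-type cyclisation of polyketo esters. The enol oxygen on C8a is then acetylated (19), acetate-mediated enolisation of the propanoyl CH2 transfers the acetyl group from oxygen to carbon through a six-membered transition state (Baker–Venkataraman step, C2–C3 bond, 20), and the 1,3-diketone cyclodehydrates (6-exo-trig addition of the C8a enol oxygen to the new ketone, then loss of water) to the γ-pyrone ring B, as in a Kostanecki–Robinson chromone synthesis. No stereocentre is created; the transient side-chain centre of 20 is erased on dehydration and the quaternary C6 has no α-hydrogen. The step needs site selectivity between the two oxygens that flank C4a: the C5 oxygen is locked as its methyl ether, so only the C8a oxygen can become O1. The Z geometry of the enone holds the C4 ketone away from the β-keto ester carbon, which shuts off the competing aldol mode of ring closure, and acetylation of the C7 enol oxygen is unproductive but reversible under acetate, so the material should funnel to 21.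

Step 13
Reactants: 21 (6S)-6-(CbCH2)-5-methoxy-2,3-dimethyl-6-prenyl-4H-chromene-4,7(6H)-dione
Product: 22 (2R,3S,6S)-6-(CbCH2)-5-methoxy-2,3-dimethyl-6-prenyl-2,3-dihydro-4H-chromene-4,7(6H)-dione
Conditions: Cu(OAc)2·H2O (5 mol %), DTBM-SEGPHOS (5.5 mol %, enantiomer chosen for the 2R product), (EtO)2MeSiH (3 equiv), t-BuOH (3 equiv), toluene, 0 °C to rt
Reagents that add atoms: none
Why: Ligand-controlled copper hydride 1,4-reduction is known for chromones and spares isolated alkenes; hydride should add to C2, the least hindered β-carbon (C5 carries the methoxy group next to the quaternary centre), on the face selected by the ligand (2R), and the enolate should then be protonated at C3 anti to the pseudo-axial C2 methyl group, which gives the cis (3S) isomer under kinetic control.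

Step 14
Reactants: 22 (2R,3S,6S)-6-(CbCH2)-5-methoxy-2,3-dimethyl-6-prenyl-2,3-dihydro-4H-chromene-4,7(6H)-dione
Product: 23 (2R,3S,6R)-6-(CbCH2)-4-hydroxy-2,3-dimethyl-6-prenyl-2H-chromene-5,7(3H,6H)-dione
Conditions: LiCl (10 equiv), DMSO, 110 °C; then aqueous NH4Cl
Reagents that add atoms: none
Why: SN2 attack of chloride on the methyl group of the vinylogous ester, with a stabilised triketone enolate as leaving group, is the usual unmasking of methyl enol ethers of acylphloroglucinol-type triketones, and the neutral, non-basic medium should leave C2 and C3 untouched and not attack the secondary C2–O1 bond.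

Step 15
Reactants: 23 (2R,3S,6R)-6-(CbCH2)-4-hydroxy-2,3-dimethyl-6-prenyl-2H-chromene-5,7(3H,6H)-dione; 24 (E)-cinnamaldehyde
Product: 25 (3S)-3-[(2R,3S,6R)-6-(CbCH2)-4-hydroxy-2,3-dimethyl-5,7-dioxo-6-prenyl-3,5,6,7-tetrahydro-2H-chromen-8-yl]-3-phenylpropanal
Conditions: (S)-α,α-diphenylprolinol trimethylsilyl ether (20 mol %), PhCO2H (20 mol %), CH2Cl2, rt
Reagents that add atoms: none
Why: Iminium-ion-catalysed Michael addition of enolised cyclic 1,3-dicarbonyl compounds to enals is well known; C8 is the only free nucleophilic carbon, and the silyloxydiphenylmethyl group shields one face of the (E)-iminium ion so that C8 should add to the other and set the benzylic centre as S.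

Step 16
Reactants: 25 (3S)-3-[(2R,3S,6R)-6-(CbCH2)-4-hydroxy-2,3-dimethyl-5,7-dioxo-6-prenyl-3,5,6,7-tetrahydro-2H-chromen-8-yl]-3-phenylpropanal
Product: 26 (3S)-3-[(2R,3S,6R)-6-(CbCH2)-4-hydroxy-2,3-dimethyl-5,7-dioxo-6-prenyl-3,5,6,7-tetrahydro-2H-chromen-8-yl]-3-phenylpropanoic acid (target)
Conditions: NaClO2, NaH2PO4, 2-methyl-2-butene (excess), t-BuOH/H2O, 0 °C to rt
Reagents that add atoms: sodium chlorite, [Na+].[O-]Cl=O
Why: Pinnick oxidation converts the aldehyde into the acid under buffered, weakly acidic conditions that do not enolise C3 or touch the benzylic centre, the alkene scavenger protecting the prenyl and isopropenyl groups from hypochlorous acid.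

**Compound list**

1 | (1S,5S)-(−)-verbenone | CC1=CC(=O)[C@H]2C[C@@H]1C2(C)C | starting material
2 | (1S,3R)-3-acetyl-2,2-dimethylcyclobutane-1-carboxylic acid | CC(=O)[C@@H]1C[C@H](C(=O)O)C1(C)C | intermediate
3 | (1S,3S)-2,2-dimethyl-3-(prop-1-en-2-yl)cyclobutane-1-carboxylic acid | C=C(C)[C@@H]1C[C@H](C(=O)O)C1(C)C | intermediate
4 | [(1S,3S)-2,2-dimethyl-3-(prop-1-en-2-yl)cyclobutyl]methanol | C=C(C)[C@@H]1C[C@H](CO)C1(C)C | intermediate
5 | (1S,3S)-1-(iodomethyl)-2,2-dimethyl-3-(prop-1-en-2-yl)cyclobutane | C=C(C)[C@@H]1C[C@H](CI)C1(C)C | intermediate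
6 | methyl acetoacetate | COC(=O)CC(C)=O | starting material
7 | methyl 2-(CbCH2)-3-oxobutanoate (both C2 epimers) | C=C(C)[C@@H]1C[C@H](CC(C(C)=O)C(=O)OC)C1(C)C | intermediate
8 | tert-butyl (R)-valinate | CC(C)[C@@H](N)C(=O)OC(C)(C)C | starting material
9 | methyl (2Z)-3-{[(2R)-1-tert-butoxy-3-methyl-1-oxobutan-2-yl]amino}-2-(CbCH2)but-2-enoate | C=C(C)[C@@H]1C[C@H](C/C(C(=O)OC)=C(C)/N[C@H](C(C)C)C(=O)OC(C)(C)C)C1(C)C | intermediate
10 | ketimine of 11 with tert-butyl (R)-valinate (quaternary carbon S) | C=C(C)[C@@H]1C[C@H](C[C@@](CC=C(C)C)(C(C)=N[C@H](C(C)C)C(=O)OC(C)(C)C)C(=O)OC)C1(C)C | intermediate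
11 | methyl (2S)-2-acetyl-2-(CbCH2)-5-methylhex-4-enoate | C=C(C)[C@@H]1C[C@H](C[C@@](CC=C(C)C)(C(C)=O)C(=O)OC)C1(C)C | intermediate
12 | methyl (2S)-2-(CbCH2)-2-{1-[(diethoxyphosphoryl)oxy]ethenyl}-5-methylhex-4-enoate | C=C(C)[C@@H]1C[C@H](C[C@@](CC=C(C)C)(C(=C)OP(=O)(OCC)OCC)C(=O)OC)C1(C)C | intermediate
13 | methyl (2S)-2-(CbCH2)-2-ethynyl-5-methylhex-4-enoate | C=C(C)[C@@H]1C[C@H](C[C@@](CC=C(C)C)(C#C)C(=O)OC)C1(C)C | intermediate
14 | tert-butyl (4S)-4-(CbCH2)-4-ethynyl-7-methyl-3-oxooct-6-enoate | C=C(C)[C@@H]1C[C@H](C[C@@](CC=C(C)C)(C#C)C(=O)CC(=O)OC(C)(C)C)C1(C)C | intermediate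
15 | tert-butyl (4S)-4-(CbCH2)-4-prenyl-3,7-dioxonon-5-ynoate | C=C(C)[C@@H]1C[C@H](C[C@@](CC=C(C)C)(C#CC(=O)CC)C(=O)CC(=O)OC(C)(C)C)C1(C)C | intermediate
16 | tert-butyl (4S,5Z)-4-(CbCH2)-5-methoxy-4-prenyl-3,7-dioxonon-5-enoate | C=C(C)[C@@H]1C[C@H](C[C@@](CC=C(C)C)(/C(OC)=C/C(=O)CC)C(=O)CC(=O)OC(C)(C)C)C1(C)C | intermediate
17 | (4S,5Z)-4-(CbCH2)-5-methoxy-4-prenylnona-1,5-diene-1,3,7-trione (acylketene) | C=C(C)[C@@H]1C[C@H](C[C@@](CC=C(C)C)(/C(OC)=C/C(=O)CC)C(=O)C=C=O)C1(C)C | intermediate
18 | (6S)-6-(CbCH2)-3-hydroxy-5-methoxy-6-prenyl-4-propanoylcyclohexa-2,4-dien-1-one | C=C(C)[C@@H]1C[C@H](C[C@@]2(CC=C(C)C)C(OC)=C(C(=O)CC)C(O)=CC2=O)C1(C)C | intermediate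
19 | (4S)-4-(CbCH2)-5-methoxy-3-oxo-4-prenyl-6-propanoylcyclohexa-1,5-dien-1-yl acetate | C=C(C)[C@@H]1C[C@H](C[C@@]2(CC=C(C)C)C(OC)=C(C(=O)CC)C(OC(C)=O)=CC2=O)C1(C)C | intermediate
20 | (6S)-6-(CbCH2)-3-hydroxy-5-methoxy-4-(2-methyl-3-oxobutanoyl)-6-prenylcyclohexa-2,4-dien-1-one (side-chain epimers) | C=C(C)[C@@H]1C[C@H](C[C@@]2(CC=C(C)C)C(OC)=C(C(=O)C(C)C(C)=O)C(O)=CC2=O)C1(C)C | intermediate
21 | (6S)-6-(CbCH2)-5-methoxy-2,3-dimethyl-6-prenyl-4H-chromene-4,7(6H)-dione | C=C(C)[C@@H]1C[C@H](C[C@@]2(CC=C(C)C)C(OC)=C3C(=O)C(C)=C(C)OC3=CC2=O)C1(C)C | intermediate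
22 | (2R,3S,6S)-6-(CbCH2)-5-methoxy-2,3-dimethyl-6-prenyl-2,3-dihydro-4H-chromene-4,7(6H)-dione | C=C(C)[C@@H]1C[C@H](C[C@@]2(CC=C(C)C)C(OC)=C3C(=O)[C@@H](C)[C@@H](C)OC3=CC2=O)C1(C)C | intermediate
23 | (2R,3S,6R)-6-(CbCH2)-4-hydroxy-2,3-dimethyl-6-prenyl-2H-chromene-5,7(3H,6H)-dione | C=C(C)[C@@H]1C[C@H](C[C@@]2(CC=C(C)C)C(=O)C3=C(O)[C@@H](C)[C@@H](C)OC3=CC2=O)C1(C)C | intermediate
24 | (E)-cinnamaldehyde | O=C/C=C/c1ccccc1 | starting material
25 | (3S)-3-[(2R,3S,6R)-6-(CbCH2)-4-hydroxy-2,3-dimethyl-5,7-dioxo-6-prenyl-3,5,6,7-tetrahydro-2H-chromen-8-yl]-3-phenylpropanal | C=C(C)[C@@H]1C[C@H](C[C@@]2(CC=C(C)C)C(=O)C3=C(O)[C@@H](C)[C@@H](C)OC3=C([C@@H](CC=O)c3ccccc3)C2=O)C1(C)C | intermediate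
26 | (3S)-3-[(2R,3S,6R)-6-(CbCH2)-4-hydroxy-2,3-dimethyl-5,7-dioxo-6-prenyl-3,5,6,7-tetrahydro-2H-chromen-8-yl]-3-phenylpropanoic acid | C=C(C)[C@@H]1C[C@H](C[C@@]2(CC=C(C)C)C(=O)C3=C(O)[C@@H](C)[C@@H](C)OC3=C([C@@H](CC(=O)O)c3ccccc3)C2=O)C1(C)C | target

**Summary**

Total step count: 16. Longest linear sequence: 16 steps (1 to 26); compounds 6, 8 and 24 enter this one line.

Three steps most likely to fail:

Step 12 (proposed new method). The ketene may be captured at oxygen or lost to dimerisation faster than the weakly nucleophilic methoxy-enone carbon attacks it, or the O-to-C acetyl transfer may stall. The fallback sets out from 15 and comes back at 23. Conjugate addition of pyrrolidine (MeOH, rt) gives the enaminone tert-butyl (4S)-4-(CbCH2)-4-prenyl-3,7-dioxo-5-(pyrrolidin-1-yl)non-5-enoate F1, whose α-carbon belongs to a class known to be C-acylated by ketenes. Heating in toluene (110 °C) closes ring A to (6S)-6-(CbCH2)-3-hydroxy-6-prenyl-4-propanoyl-5-(pyrrolidin-1-yl)cyclohexa-2,4-dien-1-one F2. Classical Kostanecki–Robinson treatment (Ac2O, NaOAc, 140 °C) builds ring B, giving (6S)-6-(CbCH2)-2,3-dimethyl-6-prenyl-5-(pyrrolidin-1-yl)-4H-chromene-4,7(6H)-dione F3. The copper hydride reduction of step 13 gives (2R,3S,6S)-6-(CbCH2)-2,3-dimethyl-6-prenyl-5-(pyrrolidin-1-yl)-2,3-dihydro-4H-chromene-4,7(6H)-dione F4, and dilute aqueous HCl (THF, rt) hydrolyses the vinylogous amide to 23.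

Step 13. Hydride may be delivered to the wrong β-carbon or face of the tetrasubstituted pyrone alkene, or the cis relationship may be eroded by equilibration of the enolate. The fallback sets the two ring B centres by a reagent-controlled aldol instead; it sets out from 16 and comes back at 22. Compound 16 is heated in toluene (110 °C) without anhydride so that 18 is isolated. Boron enolisation of its propanoyl group with (−)-Ipc2BOTf and i-Pr2NEt (excess, CH2Cl2, −78 °C, the acidic hydroxy-enone being held as its boron chelate) and addition of acetaldehyde should give the syn aldol (6S)-6-(CbCH2)-3-hydroxy-4-[(2S,3R)-3-hydroxy-2-methylbutanoyl]-5-methoxy-6-prenylcyclohexa-2,4-dien-1-one F5. PPTS (toluene, 60 °C) then closes ring B by addition of the new hydroxyl to C8a and loss of water, with retention at C2, giving 22 directly.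

Step 15. Addition at the hindered, strongly acidic C8 position may be slow, reversible or poorly face-selective, and the acidic enol may sequester the amine catalyst. The fallback sets out from 23 and 24 and comes back at 26. Oxidative N-heterocyclic carbene catalysis is used: the enantiomer of an aminoindanol-derived N-mesityltriazolium chloride that gives the (S)-benzylic centre, K2CO3, 3,3',5,5'-tetra-tert-butyl-4,4'-diphenoquinone, toluene, rt. The α,β-unsaturated acyl azolium is attacked at its β-carbon by C8 and the C7 enol oxygen closes the ring, giving the C7-enol δ-lactone of 26 (a (4S)-4-phenyl-3,4-dihydropyran-2-one ring fused across C7–C8) F6. LiOH (THF/H2O, 0 °C) opens the lactone to 26.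

Further compounds
F1 | step 12 | tert-butyl (4S)-4-(CbCH2)-4-prenyl-3,7-dioxo-5-(pyrrolidin-1-yl)non-5-enoate | C=C(C)[C@@H]1C[C@H](C[C@@](CC=C(C)C)(C(N2CCCC2)=CC(=O)CC)C(=O)CC(=O)OC(C)(C)C)C1(C)C
F2 | step 12 | (6S)-6-(CbCH2)-3-hydroxy-6-prenyl-4-propanoyl-5-(pyrrolidin-1-yl)cyclohexa-2,4-dien-1-one | C=C(C)[C@@H]1C[C@H](C[C@@]2(CC=C(C)C)C(N3CCCC3)=C(C(=O)CC)C(O)=CC2=O)C1(C)C
F3 | step 12 | (6S)-6-(CbCH2)-2,3-dimethyl-6-prenyl-5-(pyrrolidin-1-yl)-4H-chromene-4,7(6H)-dione | C=C(C)[C@@H]1C[C@H](C[C@@]2(CC=C(C)C)C(N4CCCC4)=C3C(=O)C(C)=C(C)OC3=CC2=O)C1(C)C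
F4 | step 12 | (2R,3S,6S)-6-(CbCH2)-2,3-dimethyl-6-prenyl-5-(pyrrolidin-1-yl)-2,3-dihydro-4H-chromene-4,7(6H)-dione | C=C(C)[C@@H]1C[C@H](C[C@@]2(CC=C(C)C)C(N4CCCC4)=C3C(=O)[C@@H](C)[C@@H](C)OC3=CC2=O)C1(C)C
F5 | step 13 | (6S)-6-(CbCH2)-3-hydroxy-4-[(2S,3R)-3-hydroxy-2-methylbutanoyl]-5-methoxy-6-prenylcyclohexa-2,4-dien-1-one | C=C(C)[C@@H]1C[C@H](C[C@@]2(CC=C(C)C)C(OC)=C(C(=O)[C@@H](C)[C@@H](C)O)C(O)=CC2=O)C1(C)C
F6 | step 15 | C7-enol δ-lactone of 26 ((4S)-4-phenyl-3,4-dihydropyran-2-one fused across C7–C8) | C=C(C)[C@@H]1C[C@H](C[C@@]2(CC=C(C)C)C(=O)C3=C(O[C@H](C)[C@H](C)C3=O)C4=C2OC(=O)C[C@H]4c5ccccc5)C1(C)C
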